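**Plan**
- The retrosynthesis first removes three benzyl groups, then takes the C5 methyl of ring B back to a formyl group. Formyl group and B–C ester together are traced to the C2=C3 bond of a 2-arylbenzofuran (ozonolysis transform).
- Enabling feature: in ring B (numbered from its ester carbon C1), O4 carries the ring C acyl carbon and is ortho to the C5 methyl. O4, that acyl carbon and the C5 methyl carbon are therefore O1, C2 and C3 of a benzofuran with ring B as benzo ring and ring C as 2-aryl group.
- The furan is cut at C5–C and O4–C to a C5-iodinated ring A–ring B phenol and a ring C arylacetylene. The A–B ester is cut by plain esterification, because the ring A phenol has only one ortho substituent.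
- Forward: one monomer gives both the ring A and ring B units, which are esterified, unmasked and iodinated; 2,5-dimethylresorcinol gives the alkyne. Sonogashira coupling with 5-endo-dig closure builds the only new ring, the temporary furan, which ozonolysis opens again; formyl reduction and hydrogenolysis finish.
- Stereochemistry: the target has no stereocentre and no stereogenic double bond, so nothing has to be set.

Key step: step 12

Assumptions: MOMCl, MeI, NIS, DCC, the Ohira–Bestmann reagent and the catalysts are taken as commercial reagents. In step 3 the carboxyl OH oxygen is taken to come from hydroxide (acyl–oxygen cleavage).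

**Route**

Step 1
Reactants: 1 methyl 2,4-dihydroxy-3,6-dimethylbenzoate
Product: 2 methyl 2-hydroxy-4-(methoxymethoxy)-3,6-dimethylbenzoate
Conditions: MOMCl (1.1 equiv), K2CO3, acetone, 0 °C to rt
Reagents that add atoms: chloromethyl methyl ether (MOMCl), COCCl
Why: Williamson-type O-alkylation should go only at O4, because the 2-hydroxyl is held in a hydrogen bond to the ester carbonyl and is the poorer nucleophile.

Step 2
Reactants: 2 methyl 2-hydroxy-4-(methoxymethoxy)-3,6-dimethylbenzoate
Product: 3 methyl 2-methoxy-4-(methoxymethoxy)-3,6-dimethylbenzoate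
Conditions: MeI, K2CO3, DMF, 50 °C
Reagents that add atoms: iodomethane, CI
Why: With O4 capped, Williamson etherification of the chelated 2-hydroxyl proceeds under K2CO3 in warm DMF, and the MOM acetal is inert to base.

Step 3
Reactants: 3 methyl 2-methoxy-4-(methoxymethoxy)-3,6-dimethylbenzoate
Product: 4 2-methoxy-4-(methoxymethoxy)-3,6-dimethylbenzoic acid
Conditions: KOH, DMSO/H2O, 90 °C; then 1 M HCl to pH 3–4, 0 °C
Reagents that add atoms: potassium hydroxide, [K+].[OH-]
Why: Saponification with poorly solvated hydroxide in hot aqueous DMSO is the standard way to hydrolyse di-ortho-substituted benzoates; the acetal and aryl ethers are base-stable and a cold, brief acidification should leave the MOM group in place.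

Step 4
Reactants: 4 2-methoxy-4-(methoxymethoxy)-3,6-dimethylbenzoic acid; 5 benzyl bromide
Product: 6 benzyl 2-methoxy-4-(methoxymethoxy)-3,6-dimethylbenzoate
Conditions: BnBr, K2CO3, DMF, rt
Reagents that add atoms: benzyl bromide (compound 5), BrCc1ccccc1
Why: Carboxylate O-alkylation (SN2 at the benzylic carbon) forms the ester without any attack at the hindered carbonyl carbon.

Step 5
Reactants: 6 benzyl 2-methoxy-4-(methoxymethoxy)-3,6-dimethylbenzoate
Product: 7 benzyl 4-hydroxy-2-methoxy-3,6-dimethylbenzoate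
Conditions: HCl (1.25 M in MeOH), THF, rt
Reagents that add atoms: none
Why: Acid-catalysed acetal cleavage passes the methoxymethyl group to methanol, while the di-ortho-substituted benzyl ester resists acid methanolysis.

Step 6
Reactants: 4 2-methoxy-4-(methoxymethoxy)-3,6-dimethylbenzoic acid; 7 benzyl 4-hydroxy-2-methoxy-3,6-dimethylbenzoate
Product: 8 benzyl 2-methoxy-4-{[2-methoxy-4-(methoxymethoxy)-3,6-dimethylbenzoyl]oxy}-3,6-dimethylbenzoate
Conditions: DCC, DMAP (0.3 equiv), CH2Cl2, 0 °C to rt
Reagents that add atoms: none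
Why: Steglich esterification relays the O-acylisourea of 4 through an acylpyridinium ion to the phenol of 7, which has only one ortho substituent (C3 methyl; C5 bears hydrogen), and the neutral conditions spare the MOM acetal.

Step 7
Reactants: 8 benzyl 2-methoxy-4-{[2-methoxy-4-(methoxymethoxy)-3,6-dimethylbenzoyl]oxy}-3,6-dimethylbenzoate
Product: 9 benzyl 4-[(4-hydroxy-2-methoxy-3,6-dimethylbenzoyl)oxy]-2-methoxy-3,6-dimethylbenzoate
Conditions: HCl (1.25 M in MeOH), THF, rt
Reagents that add atoms: none
Why: Acid-catalysed acetal cleavage frees the ring B phenol, and both the di-ortho-substituted aryl ester and the benzyl ester should survive dilute acid at room temperature.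

Step 8
Reactants: 9 benzyl 4-[(4-hydroxy-2-methoxy-3,6-dimethylbenzoyl)oxy]-2-methoxy-3,6-dimethylbenzoate
Product: 10 benzyl 4-[(4-hydroxy-5-iodo-2-methoxy-3,6-dimethylbenzoyl)oxy]-2-methoxy-3,6-dimethylbenzoate
Conditions: NIS (1.05 equiv), DMF, 0 °C to rt, dark
Reagents that add atoms: N-iodosuccinimide, O=C1CCC(=O)N1I
Why: Electrophilic aromatic iodination should take place on ring B alone, since its free phenol makes it far more nucleophilic than the O-acylated ring A and C5 is its only unsubstituted carbon.

Step 9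
Reactants: 11 2,5-dimethylresorcinol
Product: 13 2,4-dihydroxy-3,6-dimethylbenzaldehyde, via aryl iminium chloride 12 (not isolated)
Conditions: POCl3, DMF, 0 °C to rt; then H2O, 50 °C
Reagents that add atoms: N,N-dimethylformamide, CN(C)C=O; water, O
Why: Vilsmeier–Haack formylation attacks one of the two equivalent free positions, each ortho to one hydroxyl and para to the other, and the iminium group deactivates the ring against a second attack before hydrolysis.

Step 10
Reactants: 13 2,4-dihydroxy-3,6-dimethylbenzaldehyde; 5 benzyl bromide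
Product: 14 2,4-bis(benzyloxy)-3,6-dimethylbenzaldehyde
Conditions: BnBr (2.5 equiv), K2CO3, DMF, 60 °C
Reagents that add atoms: benzyl bromide (compound 5), BrCc1ccccc1
Why: Williamson etherification with excess benzyl bromide in warm DMF alkylates both phenols, including the one hydrogen-bonded to the formyl group.

Step 11
Reactants: 14 2,4-bis(benzyloxy)-3,6-dimethylbenzaldehyde
Product: 15 1,3-bis(benzyloxy)-4-ethynyl-2,5-dimethylbenzene
Conditions: dimethyl (1-diazo-2-oxopropyl)phosphonate, K2CO3, MeOH/THF, 0 °C to rt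
Reagents that add atoms: dimethyl (1-diazo-2-oxopropyl)phosphonate (Ohira–Bestmann reagent), COP(=O)(OC)C(=[N+]=[N-])C(C)=O
Why: Seyferth–Gilbert homologation in the Ohira–Bestmann variant: methanolysis releases the diazomethylphosphonate anion, which adds to the non-enolisable aldehyde, loses dimethyl phosphate and N2, and the alkylidene carbene rearranges to the terminal alkyne.

Step 12
Reactants: 10 benzyl 4-[(4-hydroxy-5-iodo-2-methoxy-3,6-dimethylbenzoyl)oxy]-2-methoxy-3,6-dimethylbenzoate; 15 1,3-bis(benzyloxy)-4-ethynyl-2,5-dimethylbenzene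
Product: 17 benzyl 4-[({2-[2,4-bis(benzyloxy)-3,6-dimethylphenyl]-6-methoxy-4,7-dimethyl-1-benzofuran-5-yl}carbonyl)oxy]-2-methoxy-3,6-dimethylbenzoate, via ortho-alkynylphenol 16 (not isolated)
Conditions: PdCl2(PPh3)2 (5 mol %), CuI (10 mol %), Et3N, DMF, degassed, 25 °C then 80 °C
Reagents that add atoms: none
Why: Oxidative addition of the C5–I bond of ring B to zerovalent palladium (formed in situ from the divalent precatalyst PdCl2(PPh3)2), transfer of the alkynyl group of 15 from the acetylide made with CuI and Et3N, and reductive elimination should give alkynylphenol 16, a Sonogashira coupling. At 80 °C the O4 phenoxide attacks the distal carbon of the metal-coordinated triple bond and protonolysis of the C3–metal bond frees the benzofuran; this tandem coupling–heteroannulation of ortho-iodophenols with arylacetylenes is the closest known reaction type and is well established. One ring is closed, the furan, by 5-endo-dig attack of oxygen on the alkyne, and no stereocentre is formed. The step needs a single coupling site and O-attack at the alkyne carbon remote from ring B: 10 has only one carbon–iodine bond, and the ortho relation of O4 and the C5 alkyne permits only the five-membered closure. Because the alkyne is linear, the ortho groups that would shield an activated ring C acyl carbon, and the two neighbours of O4, do not obstruct either bond formation.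

Step 13
Reactants: 17 benzyl 4-[({2-[2,4-bis(benzyloxy)-3,6-dimethylphenyl]-6-methoxy-4,7-dimethyl-1-benzofuran-5-yl}carbonyl)oxy]-2-methoxy-3,6-dimethylbenzoate
Product: 19 benzyl 4-[(4-{[2,4-bis(benzyloxy)-3,6-dimethylbenzoyl]oxy}-5-formyl-2-methoxy-3,6-dimethylbenzoyl)oxy]-2-methoxy-3,6-dimethylbenzoate, via secondary ozonide 18 (not isolated)
Conditions: O3 (1 equiv, Sudan Red 7B as indicator), CH2Cl2, −78 °C; then PPh3, −78 °C to rt
Reagents that add atoms: ozone, [O-][O+]=O
Why: Ozonolysis: ozone adds as a 1,3-dipole to the furan C2=C3 enol-ether bond, the most electron-rich alkene-type bond present, Criegee fragmentation and recombination give ozonide 18, and its reduction by PPh3 leaves C2 as the aryl ester carbonyl and C3 as a formyl group, as is established for 2-arylbenzofurans.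

Step 14
Reactants: 19 benzyl 4-[(4-{[2,4-bis(benzyloxy)-3,6-dimethylbenzoyl]oxy}-5-formyl-2-methoxy-3,6-dimethylbenzoyl)oxy]-2-methoxy-3,6-dimethylbenzoate
Product: 20 benzyl 4-[(4-{[2,4-bis(benzyloxy)-3,6-dimethylbenzoyl]oxy}-2-methoxy-3,5,6-trimethylbenzoyl)oxy]-2-methoxy-3,6-dimethylbenzoate
Conditions: Et3SiH (3 equiv), TFA, CH2Cl2, 0 °C to rt
Reagents that add atoms: none
Why: Ionic hydrogenation: Et3SiH reduces the protonated aldehyde, the benzylic oxygen function ionises in TFA to a cation stabilised by the para methoxy group at C2 of ring B, and a second hydride transfer gives the methyl group, while esters and aryl ethers are inert to the silane.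

Step 15
Reactants: 20 benzyl 4-[(4-{[2,4-bis(benzyloxy)-3,6-dimethylbenzoyl]oxy}-2-methoxy-3,5,6-trimethylbenzoyl)oxy]-2-methoxy-3,6-dimethylbenzoate
Product: 21 4-[(4-{[2,4-dihydroxy-3,6-dimethylbenzoyl]oxy}-2-methoxy-3,5,6-trimethylbenzoyl)oxy]-2-methoxy-3,6-dimethylbenzoic acid
Conditions: H2 (1 atm), 10% Pd/C, EtOAc/MeOH, rt
Reagents that add atoms: none
Why: Catalytic hydrogenolysis cleaves the two benzyl ethers of ring C and the benzyl ester of ring A at their benzylic C–O bonds, whereas aryl esters, aryl methyl ethers and the arenes are untouched.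

**Compound list**

1 | methyl 2,4-dihydroxy-3,6-dimethylbenzoate | COC(=O)c1c(C)cc(O)c(C)c1O | starting material
2 | methyl 2-hydroxy-4-(methoxymethoxy)-3,6-dimethylbenzoate | COC(=O)c1c(C)cc(OCOC)c(C)c1O | intermediate
3 | methyl 2-methoxy-4-(methoxymethoxy)-3,6-dimethylbenzoate | COC(=O)c1c(C)cc(OCOC)c(C)c1OC | intermediate
4 | 2-methoxy-4-(methoxymethoxy)-3,6-dimethylbenzoic acid (ring B unit) | OC(=O)c1c(C)cc(OCOC)c(C)c1OC | intermediate
5 | benzyl bromide | BrCc1ccccc1 | starting material
6 | benzyl 2-methoxy-4-(methoxymethoxy)-3,6-dimethylbenzoate | COCOc1cc(C)c(C(=O)OCc2ccccc2)c(OC)c1C | intermediate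
7 | benzyl 4-hydroxy-2-methoxy-3,6-dimethylbenzoate (ring A unit) | COc1c(C)c(O)cc(C)c1C(=O)OCc2ccccc2 | intermediate
8 | benzyl 2-methoxy-4-{[2-methoxy-4-(methoxymethoxy)-3,6-dimethylbenzoyl]oxy}-3,6-dimethylbenzoate | COc1c(C)c(OC(=O)c2c(C)cc(OCOC)c(C)c2OC)cc(C)c1C(=O)OCc3ccccc3 | intermediate
9 | benzyl 4-[(4-hydroxy-2-methoxy-3,6-dimethylbenzoyl)oxy]-2-methoxy-3,6-dimethylbenzoate | COc1c(C)c(OC(=O)c2c(C)cc(O)c(C)c2OC)cc(C)c1C(=O)OCc3ccccc3 | intermediate
10 | benzyl 4-[(4-hydroxy-5-iodo-2-methoxy-3,6-dimethylbenzoyl)oxy]-2-methoxy-3,6-dimethylbenzoate | COc1c(C)c(OC(=O)c2c(C)c(I)c(O)c(C)c2OC)cc(C)c1C(=O)OCc3ccccc3 | intermediate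
11 | 2,5-dimethylresorcinol (2,5-dimethylbenzene-1,3-diol) | Cc1cc(O)c(C)c(O)c1 | starting material
12 | N-[(2,4-dihydroxy-3,6-dimethylphenyl)methylidene]-N-methylmethanaminium chloride (aryl iminium chloride) | C[N+](C)=Cc1c(C)cc(O)c(C)c1O.[Cl-] | intermediate
13 | 2,4-dihydroxy-3,6-dimethylbenzaldehyde | O=Cc1c(C)cc(O)c(C)c1O | intermediate
14 | 2,4-bis(benzyloxy)-3,6-dimethylbenzaldehyde | O=Cc1c(C)cc(OCc2ccccc2)c(C)c1OCc3ccccc3 | intermediate
15 | 1,3-bis(benzyloxy)-4-ethynyl-2,5-dimethylbenzene | C#Cc1c(C)cc(OCc2ccccc2)c(C)c1OCc3ccccc3 | intermediate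
16 | benzyl 4-[(5-{[2,4-bis(benzyloxy)-3,6-dimethylphenyl]ethynyl}-4-hydroxy-2-methoxy-3,6-dimethylbenzoyl)oxy]-2-methoxy-3,6-dimethylbenzoate (ortho-alkynylphenol) | COc1c(C)c(OC(=O)c2c(C)c(C#Cc4c(C)cc(OCc5ccccc5)c(C)c4OCc6ccccc6)c(O)c(C)c2OC)cc(C)c1C(=O)OCc3ccccc3 | intermediate
17 | benzyl 4-[({2-[2,4-bis(benzyloxy)-3,6-dimethylphenyl]-6-methoxy-4,7-dimethyl-1-benzofuran-5-yl}carbonyl)oxy]-2-methoxy-3,6-dimethylbenzoate (2-arylbenzofuran) | COc1c(C)c(OC(=O)c2c(C)c3cc(-c4c(C)cc(OCc5ccccc5)c(C)c4OCc6ccccc6)oc3c(C)c2OC)cc(C)c1C(=O)OCc7ccccc7 | intermediate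
18 | secondary ozonide (1,2,4-trioxolane) across benzofuran C2–C3 of 17, racemic | COc1c(C)c(OC(=O)c2c(C)c3C4OC(OO4)(c5c(C)cc(OCc6ccccc6)c(C)c5OCc7ccccc7)Oc3c(C)c2OC)cc(C)c1C(=O)OCc8ccccc8 | intermediate
19 | benzyl 4-[(4-{[2,4-bis(benzyloxy)-3,6-dimethylbenzoyl]oxy}-5-formyl-2-methoxy-3,6-dimethylbenzoyl)oxy]-2-methoxy-3,6-dimethylbenzoate | COc1c(C)c(OC(=O)c2c(C)c(C=O)c(OC(=O)c4c(C)cc(OCc5ccccc5)c(C)c4OCc6ccccc6)c(C)c2OC)cc(C)c1C(=O)OCc3ccccc3 | intermediate
20 | benzyl 4-[(4-{[2,4-bis(benzyloxy)-3,6-dimethylbenzoyl]oxy}-2-methoxy-3,5,6-trimethylbenzoyl)oxy]-2-methoxy-3,6-dimethylbenzoate | COc1c(C)c(OC(=O)c2c(C)c(C)c(OC(=O)c4c(C)cc(OCc5ccccc5)c(C)c4OCc6ccccc6)c(C)c2OC)cc(C)c1C(=O)OCc3ccccc3 | intermediate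
21 | 4-[(4-{[2,4-dihydroxy-3,6-dimethylbenzoyl]oxy}-2-methoxy-3,5,6-trimethylbenzoyl)oxy]-2-methoxy-3,6-dimethylbenzoic acid (CNP0425440.0) | COc1c(C)c(OC(=O)c2c(C)c(C)c(OC(=O)c3c(C)cc(O)c(C)c3O)c(C)c2OC)cc(C)c1C(=O)O | target

**Step count and risks**

Total steps: 15. Longest linear sequence: 12 steps (steps 1–8, then 12–15, through ring A unit 7); the alkyne branch (steps 9–11) joins at step 12.

Steps most likely to fail:

1. Step 12. Oxidative addition into the electron-rich, doubly ortho-substituted iodophenolate may be slow, so that oxidative homocoupling of the alkyne outruns cross-coupling, or the sequence may stop at the uncyclised alkynylphenol. The fallback sets out from 10 and separates the two events. Acetylation (Ac2O, pyridine, DMAP) would give the less electron-rich aryl acetate benzyl 4-{[4-(acetyloxy)-5-iodo-2-methoxy-3,6-dimethylbenzoyl]oxy}-2-methoxy-3,6-dimethylbenzoate F1. Sonogashira coupling of F1 with 15 would give the ortho-alkynylaryl acetate F2. Cs2CO3 in MeOH/THF would then remove the acetate, and the phenoxide of 16 would close 5-endo-dig, so the route is rejoined at 17. The hindered depside and benzyl esters should be far slower to methanolyse than the aryl acetate.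

2. Step 13. Ozone may over-oxidise, attacking the electron-rich resorcinol diether ring C or the benzylic C–H bonds of the benzyl ethers in competition with the furan double bond. The fallback sets out from 17 and uses singlet oxygen, which does not react with simple alkoxyarenes. Sensitised photooxygenation (tetraphenylporphyrin, O2, visible light, CH2Cl2, −78 °C) should give by [2+2] cycloaddition the 1,2-dioxetane across benzofuran C2–C3, F3. On warming, F3 cleaves thermally to the aryl ester and the formyl group, returning to the route at 19.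

3. Step 14. The benzylic cation may be intercepted by the neighbouring aroyloxy carbonyl oxygen (acyl transfer or reductive loss of the ester), and benzyl ethers may be partly lost in TFA. The fallback sets out from 19 and avoids cationic intermediates. Condensation with p-toluenesulfonyl hydrazide (MeOH/THF, rt) would give the (E)-tosylhydrazone of 19, F4. Reduction of F4 with catecholborane in CHCl3, then NaOAc·3H2O at reflux, expels sulfinate and N2 and delivers the methyl group, returning to the route at 20.

Further compounds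
F1 | step 12 | benzyl 4-{[4-(acetyloxy)-5-iodo-2-methoxy-3,6-dimethylbenzoyl]oxy}-2-methoxy-3,6-dimethylbenzoate | COc1c(C)c(OC(=O)c2c(C)c(I)c(OC(C)=O)c(C)c2OC)cc(C)c1C(=O)OCc3ccccc3
F2 | step 12 | benzyl 4-{[4-(acetyloxy)-5-{[2,4-bis(benzyloxy)-3,6-dimethylphenyl]ethynyl}-2-methoxy-3,6-dimethylbenzoyl]oxy}-2-methoxy-3,6-dimethylbenzoate | COc1c(C)c(OC(=O)c2c(C)c(C#Cc4c(C)cc(OCc5ccccc5)c(C)c4OCc6ccccc6)c(OC(C)=O)c(C)c2OC)cc(C)c1C(=O)OCc3ccccc3
F3 | step 13 | 1,2-dioxetane across benzofuran C2–C3 of 17, racemic | COc1c(C)c(OC(=O)c2c(C)c3C4OOC4(c5c(C)cc(OCc6ccccc6)c(C)c5OCc7ccccc7)Oc3c(C)c2OC)cc(C)c1C(=O)OCc8ccccc8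
F4 | step 14 | (E)-p-toluenesulfonylhydrazone of aldehyde 19 | COc1c(C)c(OC(=O)c2c(C)c(/C=N/NS(=O)(=O)c7ccc(C)cc7)c(OC(=O)c4c(C)cc(OCc5ccccc5)c(C)c4OCc6ccccc6)c(C)c2OC)cc(C)c1C(=O)OCc3ccccc3
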